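**Retrosynthetic overview**

1. The strategy rests on the C7–C1–C2–C3–C4 segment of the single cyclohexane ring. C1 is the quaternary carbinol carrying the C7H2OBz arm, C2 is the neighbouring CHOH, C3H2–C4H2 is bare, C5 is CHOBz and C6 is CHOH. With C7 as an aldehyde and C3=C4 as an alkene this segment is the γ,δ-unsaturated carbonyl retron of a Claisen rearrangement.
2. Target 24 ⇐ cyclohexene dibenzoate 22 (saturation of C3=C4, loss of two benzyl ethers) ⇐ aldehyde 19 (reduction, removal of two 2-naphthylmethyl (NAP) ethers, benzoylation of C7–OH and C5–OH; the tertiary C1–OH stays free).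
3. 19 ⇐ [3,3] shift of the L-ido 2-alkoxyglycal 18 carrying an (E)-2-(benzyloxy)vinyl group at sugar C5. This forms C1–C2 and closes the only ring, the cyclohexene, as the dihydropyran opens.
4. 18 ⇐ glycal vinyl iodide 17 (copper C–O coupling) ⇐ thioglycoside aldehyde 12 (iodo-olefination, then anomeric dehydrohalogenation).
5. 12 ⇐ 1,6-anhydro-L-idopyranose 8 ⇐ epoxide 5 (SN2 inversion at C5) ⇐ D-glucofuranose 1.

Key step: step 11

Assumption: 1 is taken as purchasable (it also follows from diacetone-D-glucose by O-benzylation and selective hydrolysis of the 5,6-acetal); thioglycosides 10–13 are drawn as the α-L anomer that the anomeric effect should favour, and any β anomer is carried along because C1 becomes sp2 in step 9.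

Locants: "sugar C1–C7" refers to the carbohydrate chain; C1–C7 without prefix refers to the target as defined in line 1. The carbocycles 19–24 are all (1S,2R,5R,6S) with these target locants.

**Route**

Step 1
Reactants: 1 3-O-benzyl-1,2-O-isopropylidene-α-D-glucofuranose
Product: 3 6-O-benzoyl-3-O-benzyl-1,2-O-isopropylidene-5-O-methanesulfonyl-α-D-glucofuranose, via 6-O-benzoate 2 (not isolated)
Conditions: BzCl (1.05 equiv), pyridine, CH2Cl2, −35 to 0 °C; then MsCl, 0 °C to rt
Reagents that add atoms: benzoyl chloride, O=C(Cl)c1ccccc1; methanesulfonyl chloride, CS(=O)(=O)Cl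
Why: Selective O-acylation of the primary 6-OH at low temperature followed by O-sulfonylation of the remaining secondary 5-OH should arm C5 for displacement without touching a stereocentre.

Step 2
Reactants: 3 6-O-benzoyl-3-O-benzyl-1,2-O-isopropylidene-5-O-methanesulfonyl-α-D-glucofuranose
Product: 5 5,6-anhydro-3-O-benzyl-1,2-O-isopropylidene-β-L-idofuranose, via 6-alkoxide mesylate 4 (not isolated)
Conditions: t-BuOK, t-BuOH–CH2Cl2, 0 °C
Reagents that add atoms: none
Why: Transesterification frees the 6-alkoxide, which displaces the 5-mesylate from the rear (intramolecular Williamson SN2 epoxide closure), so C5 is inverted from D-gluco to L-ido.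

Step 3
Reactants: 5 5,6-anhydro-3-O-benzyl-1,2-O-isopropylidene-β-L-idofuranose
Product: 8 1,6-anhydro-3-O-benzyl-β-L-idopyranose, via diol acetonide 6 (not isolated), via 3-O-benzyl-L-idose 7 (not isolated)
Conditions: aq. H2SO4 (0.2 M), 1,4-dioxane, 100 °C
Reagents that add atoms: water, O
Why: Acid opens the epoxide at the primary C6 and hydrolyses the acetonide, and the freed L-idose should close under the same acid to the 1,6-anhydride (intramolecular Fischer glycosidation), which the ido configuration favours at equilibrium, with C2–C5 untouched.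

Step 4
Reactants: 8 1,6-anhydro-3-O-benzyl-β-L-idopyranose
Product: 9 1,6-anhydro-3-O-benzyl-2,4-di-O-(2-naphthylmethyl)-β-L-idopyranose
Conditions: NaH, 2-(bromomethyl)naphthalene, Bu4NI (cat.), DMF, 0 °C to rt
Reagents that add atoms: 2-(bromomethyl)naphthalene, BrCc1ccc2ccccc2c1
Why: Williamson etherification of both free secondary hydroxyls of the base-stable anhydro sugar installs DDQ-labile NAP ethers at O2 and O4 that are orthogonal to the benzyl ether at O3.

Step 5
Reactants: 9 1,6-anhydro-3-O-benzyl-2,4-di-O-(2-naphthylmethyl)-β-L-idopyranose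
Product: 11 phenyl 3-O-benzyl-2,4-di-O-(2-naphthylmethyl)-1-thio-α-L-idopyranoside, via 6-O-trimethylsilyl thioglycoside 10 (not isolated)
Conditions: PhSSiMe3, ZnI2, CH2Cl2, rt; then K2CO3, MeOH, 0 °C
Reagents that add atoms: (phenylthio)trimethylsilane, C[Si](C)(C)Sc1ccccc1
Why: Lewis-acid-assisted opening of the strained internal acetal at C1–O6 by the silyl sulfide (thiolysis of a 1,6-anhydro sugar) should give the thioglycoside and release O6 as a labile silyl ether that methanolysis removes, the arylmethyl ethers being stable in the absence of an iodide additive.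

Step 6
Reactants: 11 phenyl 3-O-benzyl-2,4-di-O-(2-naphthylmethyl)-1-thio-α-L-idopyranoside
Product: 12 phenyl 3-O-benzyl-2,4-di-O-(2-naphthylmethyl)-1-thio-α-L-ido-hexodialdo-1,5-pyranoside
Conditions: Dess–Martin periodinane, NaHCO3, CH2Cl2, 0 °C to rt
Reagents that add atoms: none
Why: Dess–Martin oxidation of the primary alcohol under buffered, non-basic conditions should leave the sulfide alone and avoid epimerising the α-alkoxy aldehyde at sugar C5.

Step 7
Reactants: 12 phenyl 3-O-benzyl-2,4-di-O-(2-naphthylmethyl)-1-thio-α-L-ido-hexodialdo-1,5-pyranoside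
Product: 13 phenyl (6E)-3-O-benzyl-6,7-dideoxy-7-iodo-2,4-di-O-(2-naphthylmethyl)-1-thio-α-L-ido-hept-6-enopyranoside
Conditions: CrCl2, CHI3, THF–1,4-dioxane, 0 °C to rt, dark
Reagents that add atoms: iodoform, IC(I)I
Why: Takai iodo-olefination through the geminal dichromium reagent from CHI3 and CrCl2 should give the (E)-vinyl iodide by elimination from the less hindered adduct, under non-basic conditions that preserve sugar C5.

Step 8
Reactants: 13 phenyl (6E)-3-O-benzyl-6,7-dideoxy-7-iodo-2,4-di-O-(2-naphthylmethyl)-1-thio-α-L-ido-hept-6-enopyranoside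
Product: 14 (6E)-3-O-benzyl-6,7-dideoxy-7-iodo-2,4-di-O-(2-naphthylmethyl)-L-ido-hept-6-enopyranose (anomeric mixture)
Conditions: NBS, NaHCO3, acetone–H2O (9:1), −15 to 0 °C
Reagents that add atoms: water, O
Why: Bromonium activation of the anomeric sulfide and capture of the oxocarbenium ion by water (oxidative thioglycoside hydrolysis) should free the hemiacetal while the electron-poor vinyl iodide and the arylmethyl ethers are spared.

Step 9
Reactants: 14 (6E)-3-O-benzyl-6,7-dideoxy-7-iodo-2,4-di-O-(2-naphthylmethyl)-L-ido-hept-6-enopyranose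
Product: 17 (6E)-1,5-anhydro-3-O-benzyl-6,7-dideoxy-7-iodo-2,4-di-O-(2-naphthylmethyl)-L-xylo-hepta-1,6-dienitol, via anomeric mesylate 15 (not isolated), via glycosyl chloride 16 (not isolated)
Conditions: MsCl, Et3N, CH2Cl2, −20 °C to rt; then DBU, DMF, 80 °C
Reagents that add atoms: none
Why: The ether-armed anomeric mesylate should collapse to the glycosyl chloride, from which DBU removes H-2 (dehydrohalogenation of a 2-O-alkyl glycosyl halide to a 2-alkoxyglycal), the chloride-equilibrated 1,2-cis anomer supplying the antiperiplanar H-2/Cl pair.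

Step 10
Reactants: 17 (6E)-1,5-anhydro-3-O-benzyl-6,7-dideoxy-7-iodo-2,4-di-O-(2-naphthylmethyl)-L-xylo-hepta-1,6-dienitol
Product: 18 (6E)-1,5-anhydro-3,7-di-O-benzyl-6-deoxy-2,4-di-O-(2-naphthylmethyl)-L-xylo-hepta-1,6-dienitol (the L-ido glycal with an (E)-2-(benzyloxy)vinyl group at sugar C5, cis to O4 and trans to O3)
Conditions: BnOH, CuI (10 mol %), 3,4,7,8-tetramethyl-1,10-phenanthroline (20 mol %), Cs2CO3, toluene, 80 °C
Reagents that add atoms: benzyl alcohol, OCc1ccccc1
Why: Ullmann-type copper-catalysed C–O coupling of a vinyl iodide with a primary alcohol proceeds with retention of alkene geometry, so the E iodide should give the E enol ether at a temperature well below that of the sigmatropic shift.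

Step 11
Reactants: 18 (6E)-1,5-anhydro-3,7-di-O-benzyl-6-deoxy-2,4-di-O-(2-naphthylmethyl)-L-xylo-hepta-1,6-dienitol
Product: 19 (1S,2R,5R,6S)-2,6-bis(benzyloxy)-1,5-bis(2-naphthylmethoxy)cyclohex-3-ene-1-carbaldehyde
Conditions: 1,2-dichlorobenzene (degassed), Et3N (trace), sealed tube, 190 °C
Reagents that add atoms: none
Why: Heating should drive a concerted [3,3]-sigmatropic (Claisen) shift of the allyl vinyl ether O5–C1=C2 / C5–C6=C7 (sugar numbering): the enol ether carbon C2 bonds to the vinyl terminus C7 while C5–O5 breaks, giving the formyl group (target C7), the quaternary centre (target C1) and the C3=C4 alkene. The closest known reaction is the thermal Claisen rearrangement of 5-C-vinyl glycals, 2-benzyloxy glycals included, to cyclohex-3-enecarbaldehydes. The six-membered carbocycle (sugar C2, C3, C4, C5, C6, C7) closes by this one C–C bond across the pyran, through the boat, bicyclo[2.2.2]octadiene-like transition state that the two-atom C3–C4 tether between the termini enforces. Target C1 is set by sugar C5, because the vinyl group, cis to O4 and trans to O3, can reach C2 only on its own face (suprafacial delivery). Target C2 is set by the E enol ether geometry, which in the boat turns the benzyloxy group toward the C1–O5 bridge and so places it cis to the formyl carbon. The step needs the E geometry to persist and the enol ethers to escape acid, which the stereodefined coupling of step 10, the trace of amine and the rate gain from the terminal alkoxy group (a lower temperature than the unsubstituted vinyl case) should secure.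

Step 12
Reactants: 19 (1S,2R,5R,6S)-2,6-bis(benzyloxy)-1,5-bis(2-naphthylmethoxy)cyclohex-3-ene-1-carbaldehyde
Product: 20 [(1S,2R,5R,6S)-2,6-bis(benzyloxy)-1,5-bis(2-naphthylmethoxy)cyclohex-3-en-1-yl]methanol
Conditions: NaBH4, MeOH–THF, 0 °C
Reagents that add atoms: none
Why: Borohydride reduction of the non-enolisable neopentyl aldehyde should give the primary alcohol at C7 without affecting the ethers or the alkene.

Step 13
Reactants: 20 [(1S,2R,5R,6S)-2,6-bis(benzyloxy)-1,5-bis(2-naphthylmethoxy)cyclohex-3-en-1-yl]methanol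
Product: 21 (1S,2R,5R,6S)-2,6-bis(benzyloxy)-1-(hydroxymethyl)cyclohex-3-ene-1,5-diol
Conditions: DDQ (2.5 equiv), CH2Cl2–pH 7 phosphate buffer (10:1), 0 °C to rt
Reagents that add atoms: none
Why: Oxidative cleavage of the electron-rich 2-naphthylmethyl ethers by DDQ (benzylic hydride abstraction, then hydrolysis of the oxocarbenium ion, water being present to prevent acetal formation with the neighbouring hydroxyl) is selective over benzyl ethers and should expose the tertiary C1–OH and the allylic C5–OH.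

Step 14
Reactants: 21 (1S,2R,5R,6S)-2,6-bis(benzyloxy)-1-(hydroxymethyl)cyclohex-3-ene-1,5-diol
Product: 22 [(1S,2R,5R,6S)-5-(benzoyloxy)-2,6-bis(benzyloxy)-1-hydroxycyclohex-3-en-1-yl]methyl benzoate
Conditions: BzCl (2.4 equiv), pyridine, DMAP (cat.), CH2Cl2, 0 °C
Reagents that add atoms: benzoyl chloride, O=C(Cl)c1ccccc1
Why: Acylation with an acid chloride and pyridine should esterify the primary C7–OH and the secondary C5–OH, while the tertiary C1–OH, flanked by two substituted ring carbons, is too hindered to react.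

Step 15
Reactants: 22 [(1S,2R,5R,6S)-5-(benzoyloxy)-2,6-bis(benzyloxy)-1-hydroxycyclohex-3-en-1-yl]methyl benzoate
Product: 24 [(1S,2R,5R,6S)-5-(benzoyloxy)-1,2,6-trihydroxycyclohexyl]methyl benzoate (CNP0264996.1), via saturated dibenzyl ether 23 (not isolated)
Conditions: H2 (1 atm), Pd(OH)2 on carbon, EtOAc–MeOH, rt
Reagents that add atoms: none
Why: Heterogeneous catalytic hydrogenation should saturate the cis-disubstituted C3=C4 bond first and then hydrogenolyse the two benzyl ethers, benzoates being inert and no stereocentre being involved.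

**Compound list**

1 | 3-O-benzyl-1,2-O-isopropylidene-α-D-glucofuranose | OC[C@@H](O)[C@H]1O[C@@H]2OC(C)(C)O[C@@H]2[C@H]1OCc1ccccc1 | starting material
2 | 6-O-benzoyl-3-O-benzyl-1,2-O-isopropylidene-α-D-glucofuranose | O=C(OC[C@@H](O)[C@H]1O[C@@H]2OC(C)(C)O[C@@H]2[C@H]1OCc1ccccc1)c1ccccc1 | intermediate (not isolated)
3 | 6-O-benzoyl-3-O-benzyl-1,2-O-isopropylidene-5-O-methanesulfonyl-α-D-glucofuranose | O=C(OC[C@@H](OS(C)(=O)=O)[C@H]1O[C@@H]2OC(C)(C)O[C@@H]2[C@H]1OCc1ccccc1)c1ccccc1 | intermediate
4 | 3-O-benzyl-1,2-O-isopropylidene-5-O-methanesulfonyl-α-D-glucofuranose (present as its potassium 6-alkoxide) | OC[C@@H](OS(C)(=O)=O)[C@H]1O[C@@H]2OC(C)(C)O[C@@H]2[C@H]1OCc1ccccc1 | intermediate (not isolated)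
5 | 5,6-anhydro-3-O-benzyl-1,2-O-isopropylidene-β-L-idofuranose | C1O[C@@H]1[C@H]1O[C@@H]2OC(C)(C)O[C@@H]2[C@H]1OCc1ccccc1 | intermediate
6 | 3-O-benzyl-1,2-O-isopropylidene-β-L-idofuranose | OC[C@H](O)[C@H]1O[C@@H]2OC(C)(C)O[C@@H]2[C@H]1OCc1ccccc1 | intermediate (not isolated)
7 | 3-O-benzyl-L-idopyranose (anomeric mixture) | OC[C@@H]1OC(O)[C@H](O)[C@@H](OCc2ccccc2)[C@@H]1O | intermediate (not isolated)
8 | 1,6-anhydro-3-O-benzyl-β-L-idopyranose | C1O[C@@H]2[C@H](O)[C@@H](OCc3ccccc3)[C@H](O)[C@H]1O2 | intermediate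
9 | 1,6-anhydro-3-O-benzyl-2,4-di-O-(2-naphthylmethyl)-β-L-idopyranose | C1O[C@@H]2[C@H](OCc3ccc4ccccc4c3)[C@@H](OCc3ccccc3)[C@H](OCc3ccc4ccccc4c3)[C@H]1O2 | intermediate
10 | phenyl 3-O-benzyl-2,4-di-O-(2-naphthylmethyl)-1-thio-6-O-trimethylsilyl-α-L-idopyranoside | C[Si](C)(C)OC[C@@H]1O[C@@H](Sc2ccccc2)[C@H](OCc2ccc3ccccc3c2)[C@@H](OCc2ccccc2)[C@@H]1OCc1ccc2ccccc2c1 | intermediate (not isolated)
11 | phenyl 3-O-benzyl-2,4-di-O-(2-naphthylmethyl)-1-thio-α-L-idopyranoside | OC[C@@H]1O[C@@H](Sc2ccccc2)[C@H](OCc2ccc3ccccc3c2)[C@@H](OCc2ccccc2)[C@@H]1OCc1ccc2ccccc2c1 | intermediate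
12 | phenyl 3-O-benzyl-2,4-di-O-(2-naphthylmethyl)-1-thio-α-L-ido-hexodialdo-1,5-pyranoside | O=C[C@@H]1O[C@@H](Sc2ccccc2)[C@H](OCc2ccc3ccccc3c2)[C@@H](OCc2ccccc2)[C@@H]1OCc1ccc2ccccc2c1 | intermediate
13 | phenyl (6E)-3-O-benzyl-6,7-dideoxy-7-iodo-2,4-di-O-(2-naphthylmethyl)-1-thio-α-L-ido-hept-6-enopyranoside | I/C=C/[C@@H]1O[C@@H](Sc2ccccc2)[C@H](OCc2ccc3ccccc3c2)[C@@H](OCc2ccccc2)[C@@H]1OCc1ccc2ccccc2c1 | intermediate
14 | (6E)-3-O-benzyl-6,7-dideoxy-7-iodo-2,4-di-O-(2-naphthylmethyl)-L-ido-hept-6-enopyranose (anomeric mixture) | I/C=C/[C@@H]1OC(O)[C@H](OCc2ccc3ccccc3c2)[C@@H](OCc2ccccc2)[C@@H]1OCc1ccc2ccccc2c1 | intermediate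
15 | 1-O-methanesulfonate of 14 | I/C=C/[C@@H]1OC(OS(C)(=O)=O)[C@H](OCc2ccc3ccccc3c2)[C@@H](OCc2ccccc2)[C@@H]1OCc1ccc2ccccc2c1 | intermediate (not isolated)
16 | (6E)-3-O-benzyl-6,7-dideoxy-7-iodo-2,4-di-O-(2-naphthylmethyl)-L-ido-hept-6-enopyranosyl chloride (anomers) | I/C=C/[C@@H]1OC(Cl)[C@H](OCc2ccc3ccccc3c2)[C@@H](OCc2ccccc2)[C@@H]1OCc1ccc2ccccc2c1 | intermediate (not isolated)
17 | (6E)-1,5-anhydro-3-O-benzyl-6,7-dideoxy-7-iodo-2,4-di-O-(2-naphthylmethyl)-L-xylo-hepta-1,6-dienitol | I/C=C/[C@@H]1OC=C(OCc2ccc3ccccc3c2)[C@@H](OCc2ccccc2)[C@@H]1OCc1ccc2ccccc2c1 | intermediate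
18 | (6E)-1,5-anhydro-3,7-di-O-benzyl-6-deoxy-2,4-di-O-(2-naphthylmethyl)-L-xylo-hepta-1,6-dienitol | c1ccccc1CO/C=C/[C@@H]1OC=C(OCc2ccc3ccccc3c2)[C@@H](OCc2ccccc2)[C@@H]1OCc1ccc2ccccc2c1 | intermediate (key-step precursor)
19 | (1S,2R,5R,6S)-2,6-bis(benzyloxy)-1,5-bis(2-naphthylmethoxy)cyclohex-3-ene-1-carbaldehyde (formyl cis to both benzyloxy groups, trans to the C5 naphthylmethoxy group) | O=C[C@]1(OCc2ccc3ccccc3c2)[C@H](OCc2ccccc2)C=C[C@@H](OCc2ccc3ccccc3c2)[C@@H]1OCc1ccccc1 | intermediate (key-step product)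
20 | [(1S,2R,5R,6S)-2,6-bis(benzyloxy)-1,5-bis(2-naphthylmethoxy)cyclohex-3-en-1-yl]methanol | OC[C@]1(OCc2ccc3ccccc3c2)[C@H](OCc2ccccc2)C=C[C@@H](OCc2ccc3ccccc3c2)[C@@H]1OCc1ccccc1 | intermediate
21 | (1S,2R,5R,6S)-2,6-bis(benzyloxy)-1-(hydroxymethyl)cyclohex-3-ene-1,5-diol | OC[C@]1(O)[C@H](OCc2ccccc2)C=C[C@@H](O)[C@@H]1OCc1ccccc1 | intermediate
22 | [(1S,2R,5R,6S)-5-(benzoyloxy)-2,6-bis(benzyloxy)-1-hydroxycyclohex-3-en-1-yl]methyl benzoate | O=C(OC[C@]1(O)[C@H](OCc2ccccc2)C=C[C@@H](OC(=O)c2ccccc2)[C@@H]1OCc1ccccc1)c1ccccc1 | intermediate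
23 | [(1S,2R,5R,6S)-5-(benzoyloxy)-2,6-bis(benzyloxy)-1-hydroxycyclohexyl]methyl benzoate | O=C(OC[C@]1(O)[C@H](OCc2ccccc2)CC[C@@H](OC(=O)c2ccccc2)[C@@H]1OCc1ccccc1)c1ccccc1 | intermediate (not isolated)
24 | [(1S,2R,5R,6S)-5-(benzoyloxy)-1,2,6-trihydroxycyclohexyl]methyl benzoate (locants as in the overview) | O=C(OC[C@]1(O)[C@H](O)CC[C@@H](OC(=O)c2ccccc2)[C@@H]1O)c1ccccc1 | target

**Step count and risks**

Total step count: 15. Longest linear sequence: 15 steps (1 to 24); the route is fully linear and the key-step precursor 18 is reached after 10 steps.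

Steps most likely to fail:

1. Step 11 (Claisen shift). The boat-constrained shift may be outrun by thermal side processes: a dearomatising [3,3] shift of the 2-naphthylmethyl enol ether, loss of an allylic ether, or acid-catalysed cleavage of the enol ethers. Isomerisation of the benzyloxyvinyl group before the shift would erode the configuration at C2. Fallback: from 18, triisobutylaluminium (i-Bu3Al, toluene, −20 °C to rt) would promote the rearrangement at low temperature by a Lewis-acid, ion-pair pathway and reduce the aluminium-bound aldehyde in situ by β-hydride transfer (organoaluminium-promoted Claisen rearrangement–reduction). The ring tether still forces same-face delivery. This would give alcohol 20 directly and rejoin the route at 20, ahead of step 13; no compound outside the list is made (F0).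

2. Step 9 (glycal formation). In the ido series the anomerically favoured 1,2-trans chloride has no antiperiplanar H-2, so elimination may be slow, and hydrolysis back to 14 or substitution at C1 by chloride or DBU may then take over. Fallback: from 13, whose 1,2-trans sulfur is cis to H-2, oxidation with mCPBA (CH2Cl2, −78 °C) would give the phenyl sulfoxide of 13 F1. Thermolysis of it (toluene, 110 °C, P(OMe)3 as sulfenic acid trap) should effect a syn (Ei) sulfoxide elimination to the 2-alkoxyglycal. The fallback returns at 17 and bypasses 14.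

3. Step 10 (C–O coupling). The catalyst may be deactivated, or the acid- and heat-sensitive glycal may degrade under carbonate at 80 °C before the C–O bond forms, with hydrodeiodination as the competing outcome. Fallback: from 17, Miyaura borylation (B2pin2, PdCl2(PPh3)2, PPh3, KOPh, toluene, 50 °C; retention of geometry) would give the (E)-vinyl pinacol boronate F2. Chan–Lam–Evans oxidative etherification with benzyl alcohol (Cu(OAc)2, Et3N, BnOH, air, rt) reverses the polarity of the vinyl partner and runs at room temperature. It returns to the route at 18.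

Further compounds
F0 | step 11 | none | none
F1 | step 9 | phenyl (6E)-3-O-benzyl-6,7-dideoxy-7-iodo-2,4-di-O-(2-naphthylmethyl)-1-thio-α-L-ido-hept-6-enopyranoside S-oxide (epimers at sulfur) | I/C=C/[C@@H]1O[C@@H](S(=O)c2ccccc2)[C@H](OCc2ccc3ccccc3c2)[C@@H](OCc2ccccc2)[C@@H]1OCc1ccc2ccccc2c1
F2 | step 10 | (6E)-1,5-anhydro-3-O-benzyl-6,7-dideoxy-2,4-di-O-(2-naphthylmethyl)-7-(4,4,5,5-tetramethyl-1,3,2-dioxaborolan-2-yl)-L-xylo-hepta-1,6-dienitol | CC1(C)OB(/C=C/[C@@H]2OC=C(OCc3ccc4ccccc4c3)[C@@H](OCc3ccccc3)[C@@H]2OCc2ccc3ccccc3c2)OC1(C)C
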